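**Retrosynthetic overview**
1. Juncin Q comes from late C16–H allylic hydroxylation, OH-directed 11(20)-epoxidation and OH-directed 12,13-dihydroxylation of a ring A diene. The acetates are placed by silyl/acetate exchange.
2. The ten-membered ring and the γ-lactone come from a one-flask Grob ring expansion (cleavage of C3–C8) and propionate aldol of a linear 6-6-6 tricycle (rings A, B, C).
3. Ring C comes from an aldol (C3–C4, methacrolein), an acyloxyallylation (C7–C8, acrolein plus propionyl bromide) and ring-closing metathesis (C5=C6).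
4. Rings A/B come from an enantioselective Diels–Alder reaction of 2-methoxy-5-methylbenzoquinone (from o-cresol) with a crotonaldehyde-derived silyloxydiene. C20 comes from a Wittig reaction.
5. Ring order: B (quinone), then A, then C, then the ten-membered ring and lactone together (B and C merge), then the epoxide.

Locants: briarane locants of the target are used for all compounds (C1 quaternary with C15 methyl, C10 ring-fusion CH). β is the face of C15 and α is the face of H-10. TBS = tert-butyldimethylsilyl, TES = triethylsilyl.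
Assumption: the (R)-oxazaborolidinium ion is taken to give the drawn enantiomeric series in step 4; if the sense proves opposite, the equally available (S)-catalyst is used.

Step 1
Reactants: 1 o-cresol
Product: 2 2-methyl-1,4-benzoquinone
Conditions: (KSO3)2NO (2.2 equiv), KH2PO4 buffer, H2O/acetone, 0–23 °C
Reagents that add atoms: potassium nitrosodisulfonate [K+].[K+].[O]N(S(=O)(=O)[O-])S(=O)(=O)[O-]
Why: Teuber oxidation: two equivalents of the nitrosodisulfonate radical convert a phenol with a free para position into the p-quinone, and no stereocentre is involved.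

Step 2
Reactants: 2 2-methyl-1,4-benzoquinone
Product: 3 2-methoxy-5-methyl-1,4-benzoquinone
Conditions: MeOH, ZnCl2, 23 °C (2 equiv of 2, the second as oxidant)
Reagents that add atoms: methanol CO
Why: Oxidative alkoxylation of a quinone: ZnCl2-promoted conjugate addition of methanol para to the methyl-bearing carbon and redox exchange with a second equivalent of 2 give the 2,5-isomer, whose methoxy group deactivates its own C=C for step 4 and masks the later C8 carbonyl.

Step 3
Reactants: 4 crotonaldehyde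
Product: 5 (E)-1-(tert-butyldimethylsilyloxy)buta-1,3-diene
Conditions: TBSOTf, Et3N, Et2O, 0 °C
Reagents that add atoms: tert-butyldimethylsilyl triflate CC(C)(C)[Si](C)(C)OS(=O)(=O)C(F)(F)F
Why: Soft vinylogous enolisation (γ-deprotonation of the silyl-activated enal) gives the E-dienol silyl ether, a reactive 1-oxygenated diene.

Step 4
Reactants: 3 2-methoxy-5-methyl-1,4-benzoquinone; 5 (E)-1-(tert-butyldimethylsilyloxy)buta-1,3-diene
Product: 7 trans-fused ring A/B enedione (14α-OTBS; 8-OMe; 1β-Me; 10αH; 2,9-dione), via cis-fused adduct 6 (not isolated)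
Conditions: (R)-3,3-diphenyl-1-(2-methylphenyl)tetrahydro-1H,3H-pyrrolo[1,2-c][1,3,2]oxazaborole (20 mol %), HN(SO2CF3)2 (18 mol %), CH2Cl2, −78 °C; then 1,8-diazabicyclo[5.4.0]undec-7-ene (30 mol %), 23 °C
Reagents that add atoms: none
Why: Catalytic enantioselective Diels–Alder reaction: the boron cation binds the more basic vinylogous-ester carbonyl (C2=O), so only the methyl-bearing C1=C10 bond is activated with C10 as its electrophilic end, the CH2 terminus of 5 bonds to C10 and the oxygenated terminus to C1, the endo transition state places 14-O anti to C15, the catalyst face fixes the absolute configuration at C1 and C14, and base equilibration of the only enolisable centre (C10) then gives the more stable trans fusion.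

Step 5
Reactants: 7 trans-fused ring A/B enedione
Product: 8 9β-alcohol (C2 vinylogous ester kept)
Conditions: NaBH4, CeCl3·7H2O, MeOH, −78 °C
Reagents that add atoms: none
Why: Luche reduction: only the cross-conjugated C9 ketone reacts (the C2 vinylogous ester is inert), and hydride enters from the α face because the syn-axial C15 methyl blocks the β face, which gives the axial 9β-alcohol.

Step 6
Reactants: 8 9β-alcohol
Product: 9 9β-OTES ether
Conditions: TESOTf, 2,6-lutidine, CH2Cl2, −40 °C
Reagents that add atoms: triethylsilyl triflate CC[Si](CC)(CC)OS(=O)(=O)C(F)(F)F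
Why: Silyl triflate silylation protects the hindered axial alcohol for the oxidative and basic steps that follow, and no stereocentre changes.

Step 7
Reactants: 9 9β-OTES ether
Product: 10 Δ12-en-11-one
Conditions: Rh2(caprolactamate)4 (1 mol %), tBuOOH (5 equiv), K2CO3 (0.5 equiv), CH2Cl2, 23 °C
Reagents that add atoms: tert-butyl hydroperoxide CC(C)(C)OO
Why: Dirhodium-catalysed allylic C–H oxidation (tert-butylperoxy radical chain): C11 is the only allylic methylene because C14 carries the silyloxy group, so the enone forms there and C10 keeps its more stable trans arrangement.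

Step 8
Reactants: 10 Δ12-en-11-one
Product: 11 11(20),12-diene (C20 installed)
Conditions: Ph3PCH3Br, KOtBu, THF, −78 → 0 °C
Reagents that add atoms: methyltriphenylphosphonium bromide C[P+](c1ccccc1)(c1ccccc1)c1ccccc1.[Br-]
Why: Wittig methylenation: the non-stabilised ylide attacks the enone carbonyl, whereas the hindered vinylogous ester at C2 does not react.

Step 9
Reactants: 11 11(20),12-diene
Product: 12 2β-alcohol (3-methoxyallylic alcohol)
Conditions: LiAlH4, Et2O, −20 °C; aqueous NaOH work-up
Reagents that add atoms: none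
Why: 1,2-Hydride reduction of the vinylogous ester: hydride enters from the α face, opposite the adjacent axial C15 methyl, and gives the equatorial 2β-alcohol.

Step 10
Reactants: 12 2β-alcohol
Product: 13 2β,9β-bis-OTES methyl enol ether
Conditions: TESCl, imidazole, 4-dimethylaminopyridine (10 mol %), DMF, 23 °C
Reagents that add atoms: chlorotriethylsilane CC[Si](CC)(CC)Cl
Why: Silylation under basic conditions protects the acid-labile 3-methoxyallylic alcohol without ionising it.

Step 11
Reactants: 13 2β,9β-bis-OTES methyl enol ether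
Product: 14 3α-iodo-8-ketone
Conditions: N-iodosuccinimide (1.0 equiv), H2O, NaHCO3, THF, −20 °C
Reagents that add atoms: N-iodosuccinimide O=C1CCC(=O)N1I; water O
Why: Iodohydroxylation of the enol ether: the most electron-rich alkene takes up iodonium at C3, water adds at C8 and the hemiketal loses methanol, which unmasks the C8 ketone without acid (no ionisation at C2) and marks C3 for regiospecific enolate formation, so the C3 configuration is of no consequence.

Step 12
Reactants: 14 3α-iodo-8-ketone; 15 methacrolein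
Product: 18 3,4-anti aldol diphenyl phosphate (C4 side chain α-equatorial on C3), via chloromagnesium enolate 16 (not isolated), via chloromagnesium aldolate 17 (not isolated)
Conditions: iPrMgCl, THF, −78 °C; 15; then ClP(O)(OPh)2, −78 → −20 °C; pH 7 buffer
Reagents that add atoms: diphenyl chlorophosphate O=P(Cl)(Oc1ccccc1)Oc1ccccc1
Why: Halogen–magnesium exchange gives the C3(8) enolate regiospecifically, its Zimmerman–Traxler aldol addition occurs on the α face (β face blocked by the syn-axial C15 methyl) to give the equatorial side chain and the 3,4-anti carbinol expected for a cyclic E-enolate, and the aldolate is trapped as the phosphate leaving group.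

Step 13
Reactants: 19 acrolein; 20 propionyl bromide
Product: 21 3-bromoprop-1-enyl propanoate (E/Z mixture)
Conditions: ZnCl2 (2 mol %), CH2Cl2, −20 °C
Reagents that add atoms: none
Why: Lewis-acid-catalysed 1,4-addition of the acyl bromide to the enal gives the γ-bromo enol ester, whose alkene geometry is lost on metalation.

Step 14
Reactants: 18 3,4-anti aldol diphenyl phosphate; 21 3-bromoprop-1-enyl propanoate
Product: 23 8β-hydroxy-7-propanoyloxy diene (C7 chain α-axial on C8), via acyloxyallylzinc bromide 22 (not isolated)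
Conditions: activated Zn, THF, 0 °C; aqueous work-up
Reagents that add atoms: none
Why: Barbier-type α-acyloxyallylation: the carbonyl-chelated Z-allylzinc adds through its γ carbon in a chair transition state from the axial α face (the β face carries the axial 9-OTES) with the allyl chain over the less hindered C9 flank, which sets 8β-OH and the 7,8-trans diol monoester.

Step 15
Reactants: 23 8β-hydroxy-7-propanoyloxy diene
Product: 24 linear A/B/C tricycle (A/B trans; B/C cis; Δ5; 4-phosphate; 7-propanoate; 8β-OH)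
Conditions: second-generation Grubbs catalyst RuCl2(=CHPh)(PCy3)(H2IMes) (5 mol %), CH2Cl2, 40 °C
Reagents that add atoms: none
Why: Ring-closing metathesis of the vinyl and isopropenyl groups, which are gauche on C8 and C3, closes the cis-fused cyclohexene and thereby fixes the C5=C6 geometry, while the ring A diene is too hindered to take part.

Step 16
Reactants: 24 linear A/B/C tricycle
Product: 28 ten-membered (3Z,5Z)-diene 8-hydroxy-γ-lactone (2β,9β-bis-OTES; 14α-OTBS), via dipotassium alkoxide enolate 25 (not isolated), via ten-membered keto enolate 26 (not isolated), via potassium aldolate 27 (not isolated)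
Conditions: KN(SiMe3)2 (2.3 equiv), THF, −78 °C, 30 min; −78 → −30 °C; AcOH, −78 °C
Reagents that add atoms: none
Why: Proposed new method: a dianion-programmed Grob ring expansion/aldol lactonisation in which two equivalents of base first turn 24 at −78 °C into the C8 alkoxide and propionate enolate while no ketone is present; on warming the alkoxide expels the pseudo-equatorial C4 phosphate, whose C–O bond is antiperiplanar to C3–C8 in the conformationally locked cis-B/C unit (C2 axial on ring C gives the 3Z alkene, ring C hands on the 5Z alkene), and the ketone so unveiled is trapped at once by the enolate on O7, which sits on the face just vacated by C3, so C17 replaces C3 with retention at C8 (lactone trans-fused) and the epimerisable C17 methyl settles anti to C9; the closest known reaction types are the Wharton–Grob fragmentation of 1,3-diol monosulfonates and the intramolecular ester-enolate aldol lactonisation, which have not been merged or run from a preformed enolate.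

Step 17
Reactants: 28 ten-membered diene hydroxy lactone
Product: 29 2β,9β-diol
Conditions: pyridinium p-toluenesulfonate (20 mol %), MeOH/CH2Cl2, 0 → 23 °C
Reagents that add atoms: none
Why: Acid-catalysed methanolysis removes the two triethylsilyl ethers, whereas the bulkier neopentyl TBS ether at C14 stays.

Step 18
Reactants: 29 2β,9β-diol
Product: 30 2β,9β-diacetate
Conditions: Ac2O, 4-dimethylaminopyridine (20 mol %), pyridine, 23 °C
Reagents that add atoms: acetic anhydride CC(=O)OC(C)=O
Why: Nucleophile-catalysed acylation acetylates the two secondary alcohols, and the tertiary 8-OH does not react.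

Step 19
Reactants: 30 2β,9β-diacetate
Product: 31 14α-alcohol
Conditions: HF·pyridine, pyridine, THF, 23 °C
Reagents that add atoms: none
Why: Buffered fluoride desilylation frees 14-OH without acetate migration or lactone opening.

Step 20
Reactants: 31 14α-alcohol
Product: 33 12α,13α,14α-triol, via osmate ester 32 (not isolated)
Conditions: OsO4 (1.05 equiv), Me2NCH2CH2NMe2 (1.1 equiv), CH2Cl2, −78 °C; then aq Na2SO3, THF, 23 °C
Reagents that add atoms: osmium tetroxide O=[Os](=O)(=O)=O
Why: Hydroxyl-directed dihydroxylation: the OsO4–diamine complex is hydrogen-bonded by the allylic 14α-OH and delivered to C12=C13 from the α face, which gives the all-cis triol, while the exocyclic alkene and the macrocyclic diene have no allylic OH.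

Step 21
Reactants: 33 12α,13α,14α-triol
Product: 34 13α-acetate
Conditions: 2-aminoethyl diphenylborinate (10 mol %), AcCl (1.1 equiv), iPr2NEt, MeCN, 0 °C
Reagents that add atoms: acetyl chloride CC(=O)Cl
Why: Borinic-acid-catalysed site-selective acylation: the borinate of a cis-1,2-diol is acylated at its equatorial oxygen, which is O13 for either diol pair, so the axial 12- and 14-OH stay free.

Step 22
Reactants: 34 13α-acetate
Product: 35 11α,20-epoxide (16-deoxy Juncin Q)
Conditions: VO(acac)2 (5 mol %), tBuOOH, CH2Cl2, 0 °C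
Reagents that add atoms: tert-butyl hydroperoxide CC(C)(C)OO
Why: Vanadium-catalysed hydroxyl-directed epoxidation: the axial allylic 12α-OH delivers the peroxide to the α face of C11=C20 only and so sets C11.

Step 23
Reactants: 35 11α,20-epoxide
Product: 36 Juncin Q
Conditions: SeO2 (0.5 equiv), tBuOOH (2 equiv), CH2Cl2, 0 → 23 °C
Reagents that add atoms: tert-butyl hydroperoxide CC(C)(C)OO
Why: Selenium dioxide allylic hydroxylation (ene reaction then 2,3-shift): C16 is the only allylic C–H on the more substituted alkene carbon C5 (C4 is sp2, C2 and C7 carry acyloxy groups), so the primary allylic alcohol forms with the alkene geometry kept.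

**Compound list**
1 | o-cresol | Cc1ccccc1O | starting material
2 | 2-methyl-1,4-benzoquinone | CC1=CC(=O)C=CC1=O | intermediate
3 | 2-methoxy-5-methyl-1,4-benzoquinone | COC1=CC(=O)C(C)=CC1=O | intermediate
4 | crotonaldehyde | C/C=C/C=O | starting material
5 | (E)-1-(tert-butyldimethylsilyloxy)buta-1,3-diene | C=C/C=C/O[Si](C)(C)C(C)(C)C | intermediate
6 | cis-fused Diels–Alder adduct (10βH) | C1=CC[C@H]2C(=O)C(OC)=CC(=O)[C@@]2(C)[C@H]1O[Si](C)(C)C(C)(C)C | intermediate
7 | trans-fused ring A/B enedione (14α-OTBS, 8-OMe, 1β-Me, 10αH) | C1=CC[C@@H]2C(=O)C(OC)=CC(=O)[C@@]2(C)[C@H]1O[Si](C)(C)C(C)(C)C | intermediate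
8 | 9β-alcohol | C1=CC[C@@H]2[C@H](O)C(OC)=CC(=O)[C@@]2(C)[C@H]1O[Si](C)(C)C(C)(C)C | intermediate
9 | 9β-OTES ether | C1=CC[C@@H]2[C@H](O[Si](CC)(CC)CC)C(OC)=CC(=O)[C@@]2(C)[C@H]1O[Si](C)(C)C(C)(C)C | intermediate
10 | Δ12-en-11-one | C1=CC(=O)[C@@H]2[C@H](O[Si](CC)(CC)CC)C(OC)=CC(=O)[C@@]2(C)[C@H]1O[Si](C)(C)C(C)(C)C | intermediate
11 | 11(20),12-diene | C1=CC(=C)[C@@H]2[C@H](O[Si](CC)(CC)CC)C(OC)=CC(=O)[C@@]2(C)[C@H]1O[Si](C)(C)C(C)(C)C | intermediate
12 | 2β-alcohol | C1=CC(=C)[C@@H]2[C@H](O[Si](CC)(CC)CC)C(OC)=C[C@H](O)[C@@]2(C)[C@H]1O[Si](C)(C)C(C)(C)C | intermediate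
13 | 2β,9β-bis-OTES methyl enol ether | C1=CC(=C)[C@@H]2[C@H](O[Si](CC)(CC)CC)C(OC)=C[C@H](O[Si](CC)(CC)CC)[C@@]2(C)[C@H]1O[Si](C)(C)C(C)(C)C | intermediate
14 | 3α-iodo-8-ketone | C1=CC(=C)[C@@H]2[C@H](O[Si](CC)(CC)CC)C(=O)[C@@H](I)[C@H](O[Si](CC)(CC)CC)[C@@]2(C)[C@H]1O[Si](C)(C)C(C)(C)C | intermediate
15 | methacrolein | CC(=C)C=O | starting material
16 | chloromagnesium 3(8)-enolate | C1=CC(=C)[C@@H]2[C@H](O[Si](CC)(CC)CC)C(O[Mg]Cl)=C[C@H](O[Si](CC)(CC)CC)[C@@]2(C)[C@H]1O[Si](C)(C)C(C)(C)C | intermediate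
17 | chloromagnesium 3,4-anti aldolate | C1=CC(=C)[C@@H]2[C@H](O[Si](CC)(CC)CC)C(=O)[C@@H]([C@H](O[Mg]Cl)C(C)=C)[C@H](O[Si](CC)(CC)CC)[C@@]2(C)[C@H]1O[Si](C)(C)C(C)(C)C | intermediate
18 | 3,4-anti aldol diphenyl phosphate | C1=CC(=C)[C@@H]2[C@H](O[Si](CC)(CC)CC)C(=O)[C@@H]([C@H](OP(=O)(Oc4ccccc4)Oc4ccccc4)C(C)=C)[C@H](O[Si](CC)(CC)CC)[C@@]2(C)[C@H]1O[Si](C)(C)C(C)(C)C | intermediate
19 | acrolein | C=CC=O | starting material
20 | propionyl bromide | CCC(=O)Br | starting material
21 | 3-bromoprop-1-enyl propanoate (E/Z mixture) | CCC(=O)OC=CCBr | intermediate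
22 | (Z)-3-(propanoyloxy)allylzinc bromide | CCC(=O)O/C=C\C[Zn]Br | intermediate
23 | 8β-hydroxy-7-propanoyloxy diene | C1=CC(=C)[C@@H]2[C@H](O[Si](CC)(CC)CC)[C@@](O)([C@@H](OC(=O)CC)C=C)[C@@H]([C@H](OP(=O)(Oc4ccccc4)Oc4ccccc4)C(C)=C)[C@H](O[Si](CC)(CC)CC)[C@@]2(C)[C@H]1O[Si](C)(C)C(C)(C)C | intermediate
24 | linear A/B/C tricycle (A/B trans, B/C cis) | C1=CC(=C)[C@@H]2[C@H](O[Si](CC)(CC)CC)[C@@]3(O)[C@@H](OC(=O)CC)C=C(C)[C@@H](OP(=O)(Oc4ccccc4)Oc4ccccc4)[C@H]3[C@H](O[Si](CC)(CC)CC)[C@@]2(C)[C@H]1O[Si](C)(C)C(C)(C)C | intermediate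
25 | dipotassium C8 alkoxide / propionate E-enolate | C1=CC(=C)[C@@H]2[C@H](O[Si](CC)(CC)CC)[C@@]3([O-])[C@@H](O/C([O-])=C\C)C=C(C)[C@@H](OP(=O)(Oc4ccccc4)Oc4ccccc4)[C@H]3[C@H](O[Si](CC)(CC)CC)[C@@]2(C)[C@H]1O[Si](C)(C)C(C)(C)C.[K+].[K+] | intermediate
26 | ten-membered (3Z,5Z)-dien-8-one potassium ester enolate | C1=CC(=C)[C@@H]2[C@H](O[Si](CC)(CC)CC)C(=O)[C@H](/C=C(C)\C=C/[C@H](O[Si](CC)(CC)CC)[C@@]2(C)[C@H]1O[Si](C)(C)C(C)(C)C)O/C([O-])=C\C.[K+] | intermediate
27 | potassium 8-alkoxide of the lactone | C1=CC(=C)[C@@H]2[C@H](O[Si](CC)(CC)CC)[C@@]3([O-])[C@H](/C=C(C)\C=C/[C@H](O[Si](CC)(CC)CC)[C@@]2(C)[C@H]1O[Si](C)(C)C(C)(C)C)OC(=O)[C@@H]3C.[K+] | intermediate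
28 | ten-membered (3Z,5Z)-diene 8-hydroxy-γ-lactone (2β,9β-bis-OTES, 14α-OTBS) | C1=CC(=C)[C@@H]2[C@H](O[Si](CC)(CC)CC)[C@@]3(O)[C@H](/C=C(C)\C=C/[C@H](O[Si](CC)(CC)CC)[C@@]2(C)[C@H]1O[Si](C)(C)C(C)(C)C)OC(=O)[C@@H]3C | intermediate
29 | 2β,9β-diol | C1=CC(=C)[C@@H]2[C@H](O)[C@@]3(O)[C@H](/C=C(C)\C=C/[C@H](O)[C@@]2(C)[C@H]1O[Si](C)(C)C(C)(C)C)OC(=O)[C@@H]3C | intermediate
30 | 2β,9β-diacetate | C1=CC(=C)[C@@H]2[C@H](OC(C)=O)[C@@]3(O)[C@H](/C=C(C)\C=C/[C@H](OC(C)=O)[C@@]2(C)[C@H]1O[Si](C)(C)C(C)(C)C)OC(=O)[C@@H]3C | intermediate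
31 | 14α-alcohol | C1=CC(=C)[C@@H]2[C@H](OC(C)=O)[C@@]3(O)[C@H](/C=C(C)\C=C/[C@H](OC(C)=O)[C@@]2(C)[C@H]1O)OC(=O)[C@@H]3C | intermediate
32 | 12α,13α-osmate ester, diamine adduct | O=[Os]4(=O)O[C@H]1[C@@H](O4)C(=C)[C@@H]2[C@H](OC(C)=O)[C@@]3(O)[C@H](/C=C(C)\C=C/[C@H](OC(C)=O)[C@@]2(C)[C@H]1O)OC(=O)[C@@H]3C.CN(C)CCN(C)C | intermediate
33 | 12α,13α,14α-triol | O[C@H]1[C@@H](O)C(=C)[C@@H]2[C@H](OC(C)=O)[C@@]3(O)[C@H](/C=C(C)\C=C/[C@H](OC(C)=O)[C@@]2(C)[C@H]1O)OC(=O)[C@@H]3C | intermediate
34 | 13α-acetate | CC(=O)O[C@H]1[C@@H](O)C(=C)[C@@H]2[C@H](OC(C)=O)[C@@]3(O)[C@H](/C=C(C)\C=C/[C@H](OC(C)=O)[C@@]2(C)[C@H]1O)OC(=O)[C@@H]3C | intermediate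
35 | 11α,20-epoxide (16-deoxy Juncin Q) | CC(=O)O[C@H]1[C@@H](O)[C@]2(CO2)[C@@H]2[C@H](OC(C)=O)[C@@]3(O)[C@H](/C=C(C)\C=C/[C@H](OC(C)=O)[C@@]2(C)[C@H]1O)OC(=O)[C@@H]3C | intermediate
36 | Juncin Q | CC(=O)O[C@H]1[C@@H](O)[C@]2(CO2)[C@@H]2[C@H](OC(C)=O)[C@@]3(O)[C@H](/C=C(CO)\C=C/[C@H](OC(C)=O)[C@@]2(C)[C@H]1O)OC(=O)[C@@H]3C | target

**Step count and risks**
Total step count: 23. Longest linear sequence: 21 (steps 1, 2, 4–12 and 14–23, from o-cresol).

**Step 16 (proposed new step).**
- Risk: the fragmentation may outrun ester enolisation, so that the base then enolises the new ketone at C7. The potassium enolate may also collapse to a ketene on warming.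
- Fallback (known chemistry): it sets out from 24 and comes back at 28. One equivalent of KOtBu in THF/tBuOH at 0 °C (classical Wharton–Grob fragmentation) gives the isolable ten-membered keto propionate F1. Mild methanolysis of this activated α-acyloxy ketone (K2CO3, MeOH, 0 °C) gives the 7-hydroxy ketone F2. Acryloyl chloride and iPr2NEt give the keto acrylate F3. A copper hydride reductive aldol cyclisation (Cu(OAc)2·H2O, 1,1'-bis(diphenylphosphino)ferrocene, (Me2HSi)2O, THF) then forms the ester enolate chemoselectively by conjugate reduction and closes the lactone to 28.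

**Step 14.**
- Risk: the ketone is flanked by two branched carbons and the γ-acyloxyallyl metal is a weak nucleophile. The C7 configuration also rests on a transition-state argument.
- Fallback: it sets out from 18 and comes back at 28, and it moves the C7 oxygen to a later stage. Allyl bromide and Zn give the plain homoallylic alcohol F4. Ring-closing metathesis gives the 7-deoxy tricycle F5. KOtBu-induced Grob fragmentation gives the ten-membered β,γ-unsaturated ketone F6. Kinetic enolisation toward the allylic C7 (KN(SiMe3)2, −78 °C) and reagent-controlled hydroxylation with (+)-(camphorsulfonyl)oxaziridine give the 7-hydroxy ketone F2. F2 is then carried through the keto acrylate F3 and the copper hydride cyclisation to 28.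

**Step 23.**
- Risk: the selenium reagent may attack the conjugated diene or over-oxidise to the enal on the fully functionalised substrate.
- Fallback: it sets out from 35 and comes back at 36, and it replaces the ene chemistry by radical halogenation and solvolysis. N-Bromosuccinimide under visible light in PhCF3 brominates the C16 methyl through the C16–C5–C6 allyl radical at its primary end and gives the 16-bromide F7. AgOCOCF3 in aqueous acetone with CaCO3 then converts F7 into 36.

**Further compounds**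
F1 | step 16 | ten-membered keto propionate | C1=CC(=C)[C@@H]2[C@H](O[Si](CC)(CC)CC)C(=O)[C@H](/C=C(C)\C=C/[C@H](O[Si](CC)(CC)CC)[C@@]2(C)[C@H]1O[Si](C)(C)C(C)(C)C)OC(=O)CC
F2 | step 16 | 7-hydroxy ketone | C1=CC(=C)[C@@H]2[C@H](O[Si](CC)(CC)CC)C(=O)[C@H](/C=C(C)\C=C/[C@H](O[Si](CC)(CC)CC)[C@@]2(C)[C@H]1O[Si](C)(C)C(C)(C)C)O
F3 | step 16 | keto acrylate | C1=CC(=C)[C@@H]2[C@H](O[Si](CC)(CC)CC)C(=O)[C@H](/C=C(C)\C=C/[C@H](O[Si](CC)(CC)CC)[C@@]2(C)[C@H]1O[Si](C)(C)C(C)(C)C)OC(=O)C=C
F4 | step 14 | plain homoallylic alcohol | C1=CC(=C)[C@@H]2[C@H](O[Si](CC)(CC)CC)[C@@](O)(CC=C)[C@@H]([C@H](OP(=O)(Oc4ccccc4)Oc4ccccc4)C(C)=C)[C@H](O[Si](CC)(CC)CC)[C@@]2(C)[C@H]1O[Si](C)(C)C(C)(C)C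
F5 | step 14 | 7-deoxy tricycle | C1=CC(=C)[C@@H]2[C@H](O[Si](CC)(CC)CC)[C@@]3(O)CC=C(C)[C@@H](OP(=O)(Oc4ccccc4)Oc4ccccc4)[C@H]3[C@H](O[Si](CC)(CC)CC)[C@@]2(C)[C@H]1O[Si](C)(C)C(C)(C)C
F6 | step 14 | ten-membered β,γ-unsaturated ketone | C1=CC(=C)[C@@H]2[C@H](O[Si](CC)(CC)CC)C(=O)C/C=C(C)\C=C/[C@H](O[Si](CC)(CC)CC)[C@@]2(C)[C@H]1O[Si](C)(C)C(C)(C)C
F7 | step 23 | 16-bromide | CC(=O)O[C@H]1[C@@H](O)[C@]2(CO2)[C@@H]2[C@H](OC(C)=O)[C@@]3(O)[C@H](/C=C(CBr)\C=C/[C@H](OC(C)=O)[C@@]2(C)[C@H]1O)OC(=O)[C@@H]3C
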